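## The problem

Compound 16 is a (2S)-flavanone: a benzene ring A with no free position (C5 hydroxyl, C6 prenyl, C7 methoxy, C8 prenyl) is fused through C4a and C8a to the dihydropyranone ring C, which carries the 4-hydroxyphenyl ring B at C2. C2 is the only stereocentre, so no other centre can direct it and its configuration has to come from a reagent or catalyst. It is also labile: C2 is a benzylic ether carbon β to the C4 ketone, and base opens ring C by retro-oxa-Michael reaction to an achiral chalcone, so once the ketone and the O1–C2 ether coexist no basic step may follow. Ring A needs six substituents placed without regiochemical doubt, and the oxygens at C5 and C7 must be told apart. The two prenyl groups are the fragile part: a trisubstituted alkene beside a phenol cyclises to a dimethylchroman in strong acid, reacts with electrophilic halogen and with borane, and rules out hydrogenolysis, so halogenation must precede prenylation and the protecting groups must leave under mild acid. The enabling feature is that O1 bridges the C2 carbinol carbon and the aryl carbon C8a: with bromine on C8a and a free hydroxyl on C2, the O1–C8a bond can be closed by palladium catalysis without touching the C2–O bond, and keeping C4 as a carbinol during that base-mediated step removes the chalcone pathway.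

## Retrosynthesis

**16 from 15 from 14.** The two phenols of 16 are masked as methoxymethyl ethers in 15, and the C4 carbonyl of 15 is traced back to the carbinol of 14. No skeletal bond is cut. The ring closure uses carbonate base at 80 °C, where a β-aryloxy ketone would open and a β-hydroxy ketone would dehydrate, so C4 stays a carbinol until ring C exists. The forward steps must be a non-basic oxidation and a deprotection mild enough for two prenyl groups.

**14 from 13.** The O1–C8a bond is cut, giving the acyclic bromo diol 13. The neighbouring cut O1–C2 would mean substitution at a para-oxygenated benzylic carbinol, which ionises easily and loses configuration, or an oxa-Michael addition, which is reversible. The O1–C8a cut leaves C2 a spectator. The forward reaction must couple a secondary alkoxide to a di-ortho-substituted, electron-rich aryl bromide without β-hydride elimination, and must pick the right hydroxyl, which ring size decides.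

**13 from 12.** The C2 carbinol is traced back to the aryl ketone 12. An aryl alkyl ketone is the best substrate class for catalytic asymmetric reduction, so the only stereocentre is set where catalyst control is most reliable. The forward reaction must override the remote racemic carbinol of 12, which is later oxidised, and must spare alkenes and the aryl bromide.

**12 from 8 and 10 (10 from 9).** The C3–C4 bond is cut by an aldol disconnection into the ring A aldehyde 8 and the ring B methyl ketone 10, the methoxymethyl ether of 9. The opposite polarity (ring A methyl ketone plus ring B aldehyde) would create C2 in the aldol itself and demand an enantioselective aldol. The chosen cut leaves C2 as a ketone for step 8 and creates only the carbinol that is destroyed later. Aldehyde 8 cannot enolise, so a preformed enolate of 10 adds cleanly if the aldolate is quenched cold.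

**8 from 6 and 7.** Both aryl–CH2 bonds are cut at once, giving the diiodide 6 and the prenyl stannane 7. Directed metalation of a bromoarene is the obvious neighbour, but alkyllithiums exchange the bromine, lithium amides give uncertain site selectivity among three acidified positions, and a lithiated carbon next to bromine invites aryne formation. Cross-coupling at iodides puts each prenyl group where an iodine was placed. The forward reaction must discriminate C–I from C–Br and deliver the linear allyl isomer.

**6 from 5, 4, 3 and 1.** Protecting-group and substitution steps lead back to the symmetrical arene 1. In 4 only two ring positions are free and both are activated, so twofold iodination has no choice to make. The aldehyde of 3 distinguishes its ortho methoxy group by chelation, which settles O5 against O7. Formylation of 1 can only go para to one methoxy group and ortho to bromine, because both such positions are equivalent. Every regiochemical question on ring A is thus answered by symmetry or by the absence of alternatives.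

## Roads not taken

**Alternative 1:** The cut is at both aryl–CH2 bonds of ring A and afterwards at the O7–methyl bond. In the forward sense a magnesium-dependent aromatic prenyltransferase would transfer two dimethylallyl groups from dimethylallyl diphosphate A2 to C8 and C6 of (2S)-naringenin A1, giving (2S)-6,8-diprenylnaringenin A3. Methylation at O7 would then give 16.
- Merits: two operations, no protecting groups, the stereocentre comes with A1, and neutral water cannot open ring C.
- Weak points: one enzyme must accept a flavanone and serve both C6 and C8, whereas flavonoid prenyltransferases tend to be specific for one position. The second transfer has to occur on a more crowded, less soluble substrate. The donor A2 is needed in stoichiometric amount. The O7 hydroxyl of A3 lies between two prenyl groups and must be methylated beside the hydroxyls at C4' and C5; its acidity speaks for it and its crowding against it, and the base required can open ring C and racemise C2.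
- Comparison: in step count this road is clearly better (two operations against eleven) and it produces no tin or palladium waste. The chosen plan sets against that catalogue reagents throughout, regiochemistry fixed by construction (the O7 methyl group is present in 1 and O5 is singled out in step 2), no late selective methylation, and either enantiomer by choice of catalyst in step 8.

**Alternative 2:** The cut is at C8a–C8 and C6–C7 of ring A. Heating the cyclobutenone A4 with the alkynyl ether A5 would open A4 to a vinylketene, which adds to the alkyne; a second electrocyclic opening and a six-electron closure then give the phenol A6.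
- Merits: five substituents of ring A are placed regiospecifically in one thermal step with the three oxygens already differentiated, no halogen or tin is involved, and prenyl groups tolerate neutral heat.
- Weak points: A4 and A5 are not commercial and each needs several steps. The benzannulation solves ring A only, since A6 lacks the C4 carbon, ring C and the stereocentre. The last free position of A6 would have to be acylated under acidic conditions that endanger the prenyl groups. Ring C would then most directly be closed through a reversible chalcone oxa-Michael addition that is hard to render enantioselective.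
- Comparison: as a ring A synthesis this road is more elegant than steps 1 to 5 and avoids the C–I against C–Br question. Steps 1 to 5, however, deliver 8 with the C4 carbon and the C8a bromide in place, so the stereocentre and ring C follow in four reliable steps; Alternative 2 leaves that part open.

**Alternative 3:** The cut is at C2–C3. A chiral aluminium Lewis acid would ionise the acetal C–O bond of the benzodioxine enol acetal A7, and the tethered aluminium enolate carbon would add to the oxocarbenium carbon to close ring C as the silyl-protected flavanone A8.
- Merits: the C–C bond and ring C form in one step at the ketone oxidation level, so the reduction and re-oxidation of steps 8 and 10 are not needed, and no aryl halide is required.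
- Weak points: ionisation erases the acetal stereocentre, and the planar oxocarbenium ion must then be attacked on one face under the sole control of the ligand on aluminium. No substrate element assists, and this mode of control has no established generality. A stoichiometric strong Lewis acid meets two prenyl groups and two aryl silyl ethers, and it can reopen ring C of A8 and erode its enantiopurity. A7 needs methylenation of a hindered ester, and the hexasubstituted ring A still has to be built.
- Comparison: if the enantioselection worked, this road would be shorter after ring A and more redox-economical, which is conceded. The chosen plan sets against it a stereocentre fixed by a catalytic ketone reduction of proven scope and a ring closure that cannot touch it.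

Key step: step 9

Remarks on the chemistry (assumptions):
- The descriptor in the SMILES of 16 corresponds to (2S).
- The ring A carbinol carbon formed in step 7 is not controlled. Compounds 13 and 14 are each carried as the pair of epimers at that carbon, written (1RS) and (4RS) with no descriptor at that atom in the SMILES, because step 10 converts it into the C4 carbonyl.
- Stannane 7 is treated as a purchasable reagent.

## Route

Step 1
Reactants: 1 1-bromo-3,5-dimethoxybenzene
Product: 3 2-bromo-4,6-dimethoxybenzaldehyde, via aryl iminium salt 2 (not isolated)
Conditions: POCl3 (1.5 equiv), DMF, 0 °C → 90 °C; then ice–water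
Reagents that add atoms: N,N-dimethylformamide CN(C)C=O; water O
Why: Vilsmeier–Haack formylation; the chloroiminium ion attacks para to one methoxy group and ortho to the other, the usual preference of 1,3-dimethoxyarenes over the position between the two ethers, and the two such positions of 1 are equivalent. Hydrolysis of iminium salt 2 releases the aldehyde.

Step 2
Reactants: 3 2-bromo-4,6-dimethoxybenzaldehyde
Product: 4 2-bromo-6-hydroxy-4-methoxybenzaldehyde
Conditions: BCl3 (1 M in CH2Cl2, 1.5 equiv), CH2Cl2, −78 °C → 0 °C; then H2O
Reagents that add atoms: none
Why: Chelation-controlled aryl methyl ether cleavage; BCl3 binds the aldehyde oxygen and the ortho methoxy oxygen in a six-membered chelate, so only that ether is cleaved and the para methoxy group (the future C7 methoxy) remains.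

Step 3
Reactants: 4 2-bromo-6-hydroxy-4-methoxybenzaldehyde
Product: 5 2-bromo-6-hydroxy-3,5-diiodo-4-methoxybenzaldehyde
Conditions: NIS (2.3 equiv), TsOH·H2O (10 mol %), MeCN, rt, dark
Reagents that add atoms: N-iodosuccinimide O=C1CCC(=O)N1I
Why: Electrophilic aromatic iodination; the only two free positions are ortho or para to the phenol, ortho to the methoxy group and meta to the aldehyde, so both are iodinated and no regiochemical choice exists. The step is placed before any alkene is present.

Step 4
Reactants: 5 2-bromo-6-hydroxy-3,5-diiodo-4-methoxybenzaldehyde
Product: 6 2-bromo-3,5-diiodo-4-methoxy-6-(methoxymethoxy)benzaldehyde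
Conditions: MOMCl (1.5 equiv), i-Pr2NEt (2 equiv), CH2Cl2, 0 °C → rt
Reagents that add atoms: chloromethyl methyl ether COCCl
Why: O-alkylation of the phenol to its methoxymethyl ether (acetal protection). The group withstands the stannane coupling, the enolate, the transfer hydrogenation and the carbonate-mediated ring closure, and it is removed by dilute acid at the end.

Step 5
Reactants: 6 2-bromo-3,5-diiodo-4-methoxy-6-(methoxymethoxy)benzaldehyde; 7 tributyl(3-methylbut-2-en-1-yl)stannane (2.4 equiv)
Product: 8 2-bromo-4-methoxy-6-(methoxymethoxy)-3,5-bis(3-methylbut-2-en-1-yl)benzaldehyde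
Conditions: Pd(PPh3)4 (10 mol %), CuI (20 mol %), DMF, 60 °C
Reagents that add atoms: none
Why: Twofold Stille cross-coupling of aryl iodides with an allylic stannane; zerovalent palladium inserts into C–I far faster than into C–Br, so the bromide needed in step 9 is kept. The allyl group passes through an η3-allyl palladium species that reductively eliminates at its less substituted terminus, giving the linear prenyl group; the aldehyde is inert without a Lewis acid.

Step 6
Reactants: 9 4-hydroxyacetophenone
Product: 10 1-[4-(methoxymethoxy)phenyl]ethanone
Conditions: MOMCl (1.3 equiv), i-Pr2NEt (1.5 equiv), CH2Cl2, 0 °C → rt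
Reagents that add atoms: chloromethyl methyl ether COCCl
Why: O-alkylation of the phenol to its methoxymethyl ether, so that the ketone can be enolised with one equivalent of base and the ring B oxygen carries the same protecting group as ring A.

Step 7
Reactants: 10 1-[4-(methoxymethoxy)phenyl]ethanone (1.1 equiv); 8 2-bromo-4-methoxy-6-(methoxymethoxy)-3,5-bis(3-methylbut-2-en-1-yl)benzaldehyde
Product: 12 rac-3-[2-bromo-4-methoxy-6-(methoxymethoxy)-3,5-bis(3-methylbut-2-en-1-yl)phenyl]-3-hydroxy-1-[4-(methoxymethoxy)phenyl]propan-1-one, via lithium enolate 11 (not isolated)
Conditions: LiN(i-Pr)2 (1.15 equiv), THF, −78 °C; then 8, −78 °C; AcOH quench at −78 °C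
Reagents that add atoms: none
Why: Directed crossed aldol addition of a preformed lithium enolate to a non-enolisable aldehyde, forming the C3–C4 bond; the cold acidic quench prevents retro-aldol cleavage and dehydration. The new carbinol is racemic and needs no control because step 10 oxidises it.

Step 8
Reactants: 12 rac-3-[2-bromo-4-methoxy-6-(methoxymethoxy)-3,5-bis(3-methylbut-2-en-1-yl)phenyl]-3-hydroxy-1-[4-(methoxymethoxy)phenyl]propan-1-one
Product: 13 (1RS,3S)-1-[2-bromo-4-methoxy-6-(methoxymethoxy)-3,5-bis(3-methylbut-2-en-1-yl)phenyl]-3-[4-(methoxymethoxy)phenyl]propane-1,3-diol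
Conditions: RuCl[(S,S)-TsDPEN](p-cymene) (2 mol %), HCO2H/Et3N (1:1), DMF, 30 °C
Reagents that add atoms: none
Why: Noyori–Ikariya asymmetric transfer hydrogenation of an aryl alkyl ketone; the (S,S) catalyst delivers hydride through its six-membered transition state, with the aryl ring held against the arene ligand, to the face that gives the (S)-carbinol, as with acetophenone. Catalyst control should override the remote racemic carbinol, so both enantiomers of 12 give (3S) products; alkenes, aryl bromide and methoxymethyl ethers are not touched.

Step 9
Reactants: 13 (1RS,3S)-1-[2-bromo-4-methoxy-6-(methoxymethoxy)-3,5-bis(3-methylbut-2-en-1-yl)phenyl]-3-[4-(methoxymethoxy)phenyl]propane-1,3-diol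
Product: 14 (2S,4RS)-7-methoxy-5-(methoxymethoxy)-2-[4-(methoxymethoxy)phenyl]-6,8-bis(3-methylbut-2-en-1-yl)-3,4-dihydro-2H-chromen-4-ol
Conditions: Pd(OAc)2 (5 mol %), rac-2-(di-tert-butylphosphino)-1,1'-binaphthyl (6 mol %), Cs2CO3 (1.5 equiv), toluene, 80 °C
Reagents that add atoms: none
Why: Intramolecular Buchwald–Hartwig C–O coupling, the palladium-catalysed etherification of an aryl bromide by a secondary alcohol that is established for chromans. Zerovalent palladium, formed in situ from Pd(OAc)2 and the phosphine, inserts into the C8a–Br bond, the only carbon–halogen bond left after step 5. Cs2CO3 deprotonates the coordinated C2 hydroxyl, the alkoxide replaces bromide on divalent palladium, and C–O reductive elimination from the seven-membered oxapalladacycle forms O1–C8a and closes ring C as a six-membered ring (6-exo with respect to the aryl carbon). No stereocentre is created; the C2–O bond is never broken, so the S configuration from step 8 is retained, and the uncontrolled ring A carbinol becomes C4 of 14 in both configurations. Chemoselectivity between the two hydroxyls rests on ring size, since the ring A carbinol could only close a four-membered ring. The step needs reductive elimination to outrun β-hydride elimination of the secondary alkoxide; the bulky electron-rich di-tert-butyl biaryl phosphine and the two ortho substituents beside palladium both speed reductive elimination. The prenyl alkenes cannot insert because only a strained four-membered carbopalladation is within reach, and carbonate in toluene leaves the methoxymethyl ethers alone.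

Step 10
Reactants: 14 (2S,4RS)-7-methoxy-5-(methoxymethoxy)-2-[4-(methoxymethoxy)phenyl]-6,8-bis(3-methylbut-2-en-1-yl)-3,4-dihydro-2H-chromen-4-ol
Product: 15 (2S)-7-methoxy-5-(methoxymethoxy)-2-[4-(methoxymethoxy)phenyl]-6,8-bis(3-methylbut-2-en-1-yl)-2,3-dihydro-4H-chromen-4-one
Conditions: Dess–Martin periodinane (1.3 equiv), NaHCO3, CH2Cl2, 0 °C → rt
Reagents that add atoms: none
Why: Dess–Martin oxidation of a secondary benzylic alcohol to the ketone, which converts both C4 epimers into one compound. The buffered, non-basic medium spares the alkenes and acetals and gives no base to open ring C, so C2 keeps its configuration.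

Step 11
Reactants: 15 (2S)-7-methoxy-5-(methoxymethoxy)-2-[4-(methoxymethoxy)phenyl]-6,8-bis(3-methylbut-2-en-1-yl)-2,3-dihydro-4H-chromen-4-one
Product: 16 (2S)-5-hydroxy-2-(4-hydroxyphenyl)-7-methoxy-6,8-bis(3-methylbut-2-en-1-yl)-2,3-dihydro-4H-chromen-4-one
Conditions: 3 M HCl (aq.), MeOH, 40 °C
Reagents that add atoms: none
Why: Acid-catalysed acetal exchange removes both methoxymethyl ethers, the one at C5 being helped by the neighbouring carbonyl. Dilute acid at moderate temperature is the usual way to unmask prenylated flavanones and does not epimerise C2, since ring opening needs base.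

## Compound list

1 | 1-bromo-3,5-dimethoxybenzene | COc1cc(OC)cc(Br)c1 | starting material
2 | [(2-bromo-4,6-dimethoxyphenyl)methylidene]dimethylammonium dichlorophosphate | COc1cc(OC)c(C=[N+](C)C)c(Br)c1.[O-]P(=O)(Cl)Cl | intermediate
3 | 2-bromo-4,6-dimethoxybenzaldehyde | COc1cc(OC)c(C=O)c(Br)c1 | intermediate
4 | 2-bromo-6-hydroxy-4-methoxybenzaldehyde | COc1cc(O)c(C=O)c(Br)c1 | intermediate
5 | 2-bromo-6-hydroxy-3,5-diiodo-4-methoxybenzaldehyde | COc1c(I)c(O)c(C=O)c(Br)c1I | intermediate
6 | 2-bromo-3,5-diiodo-4-methoxy-6-(methoxymethoxy)benzaldehyde | COc1c(I)c(OCOC)c(C=O)c(Br)c1I | intermediate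
7 | tributyl(3-methylbut-2-en-1-yl)stannane | CCCC[Sn](CCCC)(CCCC)CC=C(C)C | starting material
8 | 2-bromo-4-methoxy-6-(methoxymethoxy)-3,5-bis(3-methylbut-2-en-1-yl)benzaldehyde | COc1c(CC=C(C)C)c(OCOC)c(C=O)c(Br)c1CC=C(C)C | intermediate
9 | 4-hydroxyacetophenone | CC(=O)c1ccc(O)cc1 | starting material
10 | 1-[4-(methoxymethoxy)phenyl]ethanone | CC(=O)c1ccc(OCOC)cc1 | intermediate
11 | lithium 1-[4-(methoxymethoxy)phenyl]ethen-1-olate | [Li+].[O-]C(=C)c1ccc(OCOC)cc1 | intermediate
12 | rac-3-[2-bromo-4-methoxy-6-(methoxymethoxy)-3,5-bis(3-methylbut-2-en-1-yl)phenyl]-3-hydroxy-1-[4-(methoxymethoxy)phenyl]propan-1-one | COc1c(CC=C(C)C)c(OCOC)c(c(Br)c1CC=C(C)C)C(O)CC(=O)c1ccc(OCOC)cc1 | intermediate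
13 | (1RS,3S)-1-[2-bromo-4-methoxy-6-(methoxymethoxy)-3,5-bis(3-methylbut-2-en-1-yl)phenyl]-3-[4-(methoxymethoxy)phenyl]propane-1,3-diol (both C1 epimers, 3S fixed) | COc1c(CC=C(C)C)c(OCOC)c(c(Br)c1CC=C(C)C)C(O)C[C@H](O)c1ccc(OCOC)cc1 | intermediate
14 | (2S,4RS)-7-methoxy-5-(methoxymethoxy)-2-[4-(methoxymethoxy)phenyl]-6,8-bis(3-methylbut-2-en-1-yl)-3,4-dihydro-2H-chromen-4-ol (both C4 epimers, 2S fixed) | COc1c(CC=C(C)C)c(OCOC)c2c(c1CC=C(C)C)O[C@H](c1ccc(OCOC)cc1)CC2O | intermediate
15 | (2S)-7-methoxy-5-(methoxymethoxy)-2-[4-(methoxymethoxy)phenyl]-6,8-bis(3-methylbut-2-en-1-yl)-2,3-dihydro-4H-chromen-4-one | COc1c(CC=C(C)C)c(OCOC)c2c(c1CC=C(C)C)O[C@H](c1ccc(OCOC)cc1)CC2=O | intermediate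
16 | (2S)-5-hydroxy-2-(4-hydroxyphenyl)-7-methoxy-6,8-bis(3-methylbut-2-en-1-yl)-2,3-dihydro-4H-chromen-4-one (CNP0121058.1) | COc1c(CC=C(C)C)c(O)c2c(c1CC=C(C)C)O[C@H](c1ccc(O)cc1)CC2=O | target

## Step count and risks

Total: 11 steps. Longest linear sequence: 10 steps (1 to 16 through steps 1–5 and 7–11); step 6 is a one-step branch.

**Step 9 (key step).** The likeliest failure is β-hydride elimination of the palladium alkoxide. The C2 alkoxide carries an activated benzylic hydrogen, and oxidative addition and reductive elimination at a di-ortho-substituted, electron-rich aryl carbon are slow, so the substrate may be diverted to the aryl ketone with loss of bromine. Fallback: setting out from 13, the closure is run as a copper-catalysed Ullmann-type etherification (CuI, 3,4,7,8-tetramethyl-1,10-phenanthroline, Cs2CO3, toluene, 110 °C). The copper alkoxide has no ready β-hydride pathway, and the same O1–C8a bond is formed. The fallback returns at 14 and makes no new compound (F0).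

**Step 5.** The allyl transfer may lose regiocontrol and give the branched 1,1-dimethylallyl isomer, the second coupling at the crowded iodide may stall, or oxidative addition at C–Br may begin once the iodides are consumed. Fallback: setting out from 6, the smaller and faster allyltributylstannane is coupled under the same palladium catalysis at 50 °C to give 2-bromo-4-methoxy-6-(methoxymethoxy)-3,5-di(prop-2-en-1-yl)benzaldehyde F1, for which no allyl regiochemistry exists. Cross-metathesis of F1 with excess 2-methylbut-2-ene and the second-generation Grubbs catalyst RuCl2(=CHPh)(H2IMes)(PCy3) in CH2Cl2 at 40 °C converts both allyl groups into prenyl groups and returns at 8.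

**Step 8.** Retro-aldol cleavage or dehydration of the β-hydroxy ketone in the formic acid–amine medium may compete with reduction, and catalyst control may be weaker for the mismatched enantiomer of 12, which would lower the enantiopurity at C2. Fallback: setting out from 12, three changes are made.
- The hydroxyl is silylated (Et3SiCl, imidazole, DMF) to give rac-3-[2-bromo-4-methoxy-6-(methoxymethoxy)-3,5-bis(3-methylbut-2-en-1-yl)phenyl]-1-[4-(methoxymethoxy)phenyl]-3-(triethylsilyloxy)propan-1-one F2, which can neither cleave nor dehydrate.
- Corey–Bakshi–Shibata reduction with (R)-2-methyl-CBS-oxazaborolidine and catecholborane in toluene at −78 °C, a reductant that leaves trisubstituted alkenes alone at that temperature, gives (1S,3RS)-3-[2-bromo-4-methoxy-6-(methoxymethoxy)-3,5-bis(3-methylbut-2-en-1-yl)phenyl]-1-[4-(methoxymethoxy)phenyl]-3-(triethylsilyloxy)propan-1-ol F3.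
- The palladium-catalysed ring closure of step 9 is applied to F3 and gives (2S,4RS)-7-methoxy-5-(methoxymethoxy)-2-[4-(methoxymethoxy)phenyl]-6,8-bis(3-methylbut-2-en-1-yl)-4-(triethylsilyloxy)-3,4-dihydro-2H-chromene F4. Bu4NF in THF removes the silyl group and returns at 14.

**Step 11.** Brønsted acid may cyclise the C6 prenyl group onto the freed C5 phenol, or add methanol or water across the alkenes, before the slower ring B methoxymethyl ether is gone. Fallback: setting out from 15, the acetals are cleaved by Lewis acid-assisted thiolysis (ZnBr2, 1-propanethiol, CH2Cl2, 0 °C). The thiol captures the methoxymethyl unit under aprotic conditions within minutes, so no protic acid meets the alkenes. The fallback returns at 16 and makes no new compound (F0).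

## Further compounds

F1 | step 5 | 2-bromo-4-methoxy-6-(methoxymethoxy)-3,5-di(prop-2-en-1-yl)benzaldehyde | COc1c(CC=C)c(OCOC)c(C=O)c(Br)c1CC=C
F2 | step 8 | rac-3-[2-bromo-4-methoxy-6-(methoxymethoxy)-3,5-bis(3-methylbut-2-en-1-yl)phenyl]-1-[4-(methoxymethoxy)phenyl]-3-(triethylsilyloxy)propan-1-one | COc1c(CC=C(C)C)c(OCOC)c(c(Br)c1CC=C(C)C)C(O[Si](CC)(CC)CC)CC(=O)c1ccc(OCOC)cc1
F3 | step 8 | (1S,3RS)-3-[2-bromo-4-methoxy-6-(methoxymethoxy)-3,5-bis(3-methylbut-2-en-1-yl)phenyl]-1-[4-(methoxymethoxy)phenyl]-3-(triethylsilyloxy)propan-1-ol | COc1c(CC=C(C)C)c(OCOC)c(c(Br)c1CC=C(C)C)C(O[Si](CC)(CC)CC)C[C@H](O)c1ccc(OCOC)cc1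
F4 | step 8 | (2S,4RS)-7-methoxy-5-(methoxymethoxy)-2-[4-(methoxymethoxy)phenyl]-6,8-bis(3-methylbut-2-en-1-yl)-4-(triethylsilyloxy)-3,4-dihydro-2H-chromene | COc1c(CC=C(C)C)c(OCOC)c2c(c1CC=C(C)C)O[C@H](c1ccc(OCOC)cc1)CC2O[Si](CC)(CC)CC
F0 | step 9 | none | none
F0 | step 11 | none | none
A1 | alternative 1 | (2S)-naringenin | Oc1cc(O)c2c(c1)O[C@H](c1ccc(O)cc1)CC2=O
A2 | alternative 1 | dimethylallyl diphosphate | CC(C)=CCOP(=O)(O)OP(=O)(O)O
A3 | alternative 1 | (2S)-6,8-diprenylnaringenin | Oc1c(CC=C(C)C)c(O)c2c(c1CC=C(C)C)O[C@H](c1ccc(O)cc1)CC2=O
A4 | alternative 2 | 2-(3-methylbut-2-en-1-yl)-3-(triisopropylsilyloxy)cyclobut-2-en-1-one | O=C1CC(O[Si](C(C)C)(C(C)C)C(C)C)=C1CC=C(C)C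
A5 | alternative 2 | 1-methoxy-5-methylhex-4-en-1-yne | COC#CCC=C(C)C
A6 | alternative 2 | 3-methoxy-2,4-bis(3-methylbut-2-enyl)-5-(triisopropylsilyloxy)phenol | COc1c(CC=C(C)C)c(O)cc(O[Si](C(C)C)(C(C)C)C(C)C)c1CC=C(C)C
A7 | alternative 3 | 5-(tert-butyldimethylsilyloxy)-2-[4-(tert-butyldimethylsilyloxy)phenyl]-7-methoxy-4-methylidene-6,8-bis(3-methylbut-2-en-1-yl)-4H-1,3-benzodioxine | C=C1OC(c2ccc(O[Si](C)(C)C(C)(C)C)cc2)Oc2c(CC=C(C)C)c(OC)c(CC=C(C)C)c(O[Si](C)(C)C(C)(C)C)c12
A8 | alternative 3 | (2S)-5-(tert-butyldimethylsilyloxy)-2-[4-(tert-butyldimethylsilyloxy)phenyl]-7-methoxy-6,8-diprenylchroman-4-one | COc1c(CC=C(C)C)c(O[Si](C)(C)C(C)(C)C)c2c(c1CC=C(C)C)O[C@H](c1ccc(O[Si](C)(C)C(C)(C)C)cc1)CC2=O
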